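## Analysis of the target

The target, 3-acetyl-2,6-dihydroxy-4-pentylphenyl 4-hydroxy-2-methoxy-6-propylbenzoate, is a depside: two separate aromatic rings joined only by one aryl ester. It has no stereocentre, so the whole problem is regiochemistry and telling five aryl oxygens apart. Ring B (the acyl half) is numbered from the carboxyl-bearing carbon C1 and carries methoxy on C2, hydroxyl on C4 and propyl on C6. Ring A (the phenol half) is numbered as an aryl methyl ketone, with acetyl on C1, oxygens on C2, C3 and C4 and pentyl on C6; the middle oxygen O3 carries the ester. The sensitive points are the aryl ester, which sits between two ortho hydroxyls and will migrate or cleave under base, the 1,2,3-trioxygenated ring A, which oxidises easily once unmasked, and the aryl ketone, which limits reductive and organometallic steps. The synthesis is hard because the ester is hindered from both sides (2,6-disubstituted acid, 2,6-disubstituted phenol) and because one oxygen must be methylated, one acylated and three left free. The strategy rests on ring B: its pattern (carboxyl carbon on C1, oxygen on C2 and C4, propyl on C6) is what a linear 3,5,7-triketo decanoate gives when its C2 is bonded to its C7. The ester carbon, the two ketone oxygens and the propyl terminus then fall into place without any aromatic substitution.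

## Retrosynthetic reasoning

**24 to 23.** The three free hydroxyls of 24 are traced back to benzyl ethers in 23. Hydrogenolysis is neutral, which matters because the ester between two ortho hydroxyls of ring A would not survive basic or nucleophilic deprotection. The forward step must cleave three O–benzyl bonds and leave the aryl ketone, the ester and the methyl ether alone.

**23 to 12 and 21 (through 22).** The ester C(=O)–O bond is cut because it is the only bond between the rings, which makes the route convergent. In 21 both flanking oxygens are benzylated, so O3 is the only site that can be acylated. The forward step has to overcome the double hindrance, which is why the acid is activated as chloride 22.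

**12 to 11 to 10 to 9.** These are adjustments on ring B: the acid comes from the methyl ester, the C2 methoxy from a hydroxyl, the C4 benzyl ether from a hydroxyl. In 9 the C2 hydroxyl is hydrogen-bonded to the ester carbonyl and the C4 hydroxyl is not, so the two oxygens can be addressed one after the other without extra protecting groups.

**9 to 7 (through 8), the key disconnection.** The ring B bond between C1 and C6 is cut and the ring is unfolded to the open chain 7; in chain numbering this is the C2–C7 bond. This is the one cut that leaves a linear chain in which every ring substituent is already encoded. Ring B therefore needs no electrophilic substitution and no regiochemical decision. The forward reaction must add the C2 enolate to the C7 ketone and then dehydrate and enolise to the aromatic ring.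

**7 to 6 to 3 and 4 (through 5); 3 to 1 and 2.** The chain is cut between C4 and C5, a Claisen-type acylation of the terminal carbon of 4 (as dianion 5) by a 3-oxohexanoyl unit. The ketone of that unit, the future C7, is masked as the cyclic ketal of 2. This makes 3 behave as a plain ester, and the chain cannot fold before it is complete.

**21 to 20 to 19 to 18 to 17.** The protecting pattern of 21 is traced back to triol 17 through the graded reactivity of its hydroxyls. O4–H is para to the acetyl group and most acidic, O3–H is an ordinary phenol, and O2–H is chelated to the ketone and least reactive. Benzyl goes on O4, a temporary acetal on O3, benzyl on O2, and the acetal is removed.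

**17 to 16 to 15 to 13 and 14.** The acetyl–ring bond is cut (Friedel–Crafts acylation) and then the pentyl–ring bond (cross-coupling of 13 with 14). Intermediate 15 is symmetric and its two open positions are equivalent, so the acylation has no regiochemical question; all three ring A oxygens are bought in place with 13.

## Alternatives that were turned down

**Alternative 1:** Ring B acid is disconnected at two exocyclic bonds, C6–propyl and C1–carboxyl, through an aryne made from the aryl fluoride A2, (3-fluoro-5-methoxyphenoxy)tri(propan-2-yl)silane.
- Forward key step: A2 is lithiated between fluorine and methoxy and loses fluoride to give the aryne. A propyl Grignard reagent adds at the aryne carbon remote from methoxy, and the arylmagnesium next to methoxy is carboxylated to A1, 2-methoxy-6-propyl-4-(triisopropylsilyloxy)benzoic acid.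
- For: one flask gives the free acid with the methoxy in place and the C4 oxygen already differentiated. No hindered ester has to be hydrolysed. On step count to the acid it is clearly stronger than steps 1–7 here.
- Against: A2 has three acidic ring positions, each between two heteroatom substituents, so the lithiation site is not secured by structure. The alkyllithium base can add to the aryne in competition with the Grignard reagent. The regiochemistry of addition rests on the inductive bias of one methoxy group. The silyl ether would have to be removed from the finished depside with fluoride, a basic reagent that invites acyl migration onto the ring A hydroxyls, or exchanged for benzyl before coupling, which gives back much of the saving.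
- Comparison: the chosen route is longer, but the position of every ring B substituent is fixed by chain connectivity, and it ends in one neutral hydrogenolysis.

**Alternative 2:** Ring A is disconnected to a 1,3-diketone A4 (pentane-2,4-dione) and an unsaturated ester A5 (ethyl (E)-oct-2-enoate).
- Forward key step: under alkoxide base the central carbon of A4 adds to A5, forming the bond between the acetyl-bearing and pentyl-bearing carbons. A methyl ketone enolate then closes on the ester to give A3, trans-4-acetyl-5-pentylcyclohexane-1,3-dione, to be aromatised later.
- For: it builds the ring A carbon skeleton from acyclic pieces with acetyl and pentyl unambiguously adjacent. On carbon–carbon bond economy for ring A it is at least as strong as buying the ring and acylating it, and it needs no cross-coupling.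
- Against: dehydrogenation of A3 leads to A6, 1-(2,4-dihydroxy-6-pentylphenyl)ethan-1-one, which lacks the C3 oxygen, the one that carries the ester. That oxygen would have to be introduced between two hydroxyls with no structural control. The β-triketone intermediate is prone to retro-Claisen loss of acetyl under the alkoxide conditions. Two stereocentres are set only to be destroyed in an extra oxidation step. Ring B and its oxygen differentiation are not addressed at all.
- Comparison: the chosen strategy starts ring A from 13, where all three oxygens are present, and spends its ring-forming step on ring B, where the substitution maps exactly onto a foldable chain.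

**Alternative 3:** Ring B is disconnected at C1–C2 and C5–C6 into the diene A8, 1,1-dimethoxy-3-(trimethylsilyloxy)buta-1,3-diene, and the alkynoate A9, methyl hex-2-ynoate.
- Forward key step: thermal [4+2] cycloaddition, then loss of one alkoxy group and of the silyl group, aromatises the adduct to A7, methyl 4-hydroxy-2-methoxy-6-propylbenzoate.
- For: two ring bonds form in one convergent step, and the C2 methoxy and C4 hydroxyl come out already differentiated. On this point it is stronger than the chosen route and would save the methylation step.
- Against: A9 is activated by one ester only and carries a β-alkyl group, so the cycloaddition needs prolonged heating. A8 is a hydrolytically fragile ketene acetal that must be made fresh and tends to oligomerise or transfer its silyl group under that heating. Stepwise conjugate addition without ring closure is a plausible diversion.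
- Comparison: the chosen route pays one extra step for oxygen differentiation but uses storable intermediates, and it takes its regiochemistry from connectivity and a chelation difference, not from frontier-orbital polarisation.

Key step: step 4

Remark on the chemistry: polycarbonyl compounds 6, 7 and 8 are drawn as keto tautomers although they should be largely enolised; the chain of 7 is numbered from the ester carbon (C1) to the propyl terminus (C10).

## Route

Step 1
Reactants: 1 methyl 3-oxohexanoate; 2 ethylene glycol
Product: 3 methyl 2-(2-propyl-1,3-dioxolan-2-yl)acetate
Conditions: p-TsOH·H2O (cat.), toluene, reflux, Dean–Stark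
Reagents that add atoms: none
Why: Acid-catalysed ketalisation driven by azeotropic removal of water; the ketone carbonyl reacts and the ester does not, and the ketal takes away the double activation of the C2 methylene so that 3 can serve as a plain ester electrophile in step 2.

Step 2
Reactants: 4 methyl acetoacetate; 3 methyl 2-(2-propyl-1,3-dioxolan-2-yl)acetate
Product: 6 methyl 3,5-dioxo-6-(2-propyl-1,3-dioxolan-2-yl)hexanoate, via dilithium dianion of methyl acetoacetate 5 (not isolated)
Conditions: 4 (2.1 equiv), LiN(i-Pr)2 (4.2 equiv, commercial solution), THF, 0 °C; then 3 (1 equiv), 0 °C → rt; AcOH quench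
Reagents that add atoms: none
Why: Claisen-type C-acylation of an acetoacetate dianion at its terminal carbon, the most nucleophilic site, by ester 3; the excess of 5 takes up the acidic proton of the new 1,3-diketone so that the acylation is not stalled.

Step 3
Reactants: 6 methyl 3,5-dioxo-6-(2-propyl-1,3-dioxolan-2-yl)hexanoate
Product: 7 methyl 3,5,7-trioxodecanoate
Conditions: 1 M aq. HCl, THF, 0 °C → rt, short; crude 7 carried on at once
Reagents that add atoms: water, O
Why: Acid-catalysed hydrolysis of the cyclic ketal; the exposure to acid is kept cold and brief and 7 is not stored, because the free triketo ester cyclises on standing.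

Step 4
Reactants: 7 methyl 3,5,7-trioxodecanoate
Product: 9 methyl 2,4-dihydroxy-6-propylbenzoate, via cyclic aldol adduct 8 (not isolated)
Conditions: 0.2 M aq. KOH (2.2 equiv), MeOH, 0 °C → rt; then 1 M HCl to pH 3
Reagents that add atoms: none
Why: Hydroxide converts 7 into its enolates; the C2 enolate, flanked by the ester and the C3 ketone, adds to the C7 ketone to give 8, which loses water and enolises at C3 and C5 to the aromatic ring of 9. The closest known reaction type is the base-mediated aldol aromatisation of 3,5,7-triketo esters to 2,4-dihydroxy-6-alkylbenzoates. The one ring is closed in the 6-(enolexo)-exo-trig mode and the new bond joins the carboxyl-bearing carbon (C1 of ring B) to the propyl-bearing carbon (C6 of ring B). The two stereocentres of 8 are transient and vanish on aromatisation, so no stereocontrol is needed. The step needs chemoselectivity for the aldol (C2 on C7) over the Claisen closure (C6 on the ester carbon) and over closure through an enol oxygen. In aqueous base C2 is deprotonated, so the ester carbonyl is part of an enolate and a poor electrophile, while the reversible aldol at the ketone is pulled forward by irreversible dehydration and aromatisation. Attack of C8 on C3 is not expected because C8 is not doubly activated. Dilute base at low temperature spares the methyl ester, which in 9 is further shielded by the ortho phenoxide and the propyl group.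

Step 5
Reactants: 9 methyl 2,4-dihydroxy-6-propylbenzoate
Product: 10 methyl 4-(benzyloxy)-2-hydroxy-6-propylbenzoate
Conditions: BnBr (1.05 equiv), K2CO3, acetone, reflux
Reagents that add atoms: benzyl bromide, BrCc1ccccc1
Why: Williamson etherification; the C2 hydroxyl is tied to the ester carbonyl by an intramolecular hydrogen bond and the C4 hydroxyl is the more acidic and more exposed, so one equivalent of benzyl bromide should alkylate O4 only.

Step 6
Reactants: 10 methyl 4-(benzyloxy)-2-hydroxy-6-propylbenzoate
Product: 11 methyl 4-(benzyloxy)-2-methoxy-6-propylbenzoate
Conditions: MeI, K2CO3, DMF, 50 °C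
Reagents that add atoms: iodomethane, CI
Why: Williamson methylation of the remaining chelated phenol under more forcing dipolar aprotic conditions; nothing else in 10 can be alkylated.

Step 7
Reactants: 11 methyl 4-(benzyloxy)-2-methoxy-6-propylbenzoate
Product: 12 4-(benzyloxy)-2-methoxy-6-propylbenzoic acid
Conditions: KOH, DMSO/H2O, 90 °C; then cold 1 M HCl
Reagents that add atoms: potassium hydroxide, [K+].[OH-]
Why: Saponification of a 2,6-disubstituted methyl benzoate, slow because of the flanking groups and therefore run hot in aqueous DMSO; the benzyl and methyl ethers are inert to hydroxide and the acid is released by cold acidification.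

Step 8
Reactants: 13 5-bromo-1,2,3-trimethoxybenzene; 14 pentylmagnesium bromide
Product: 15 1,2,3-trimethoxy-5-pentylbenzene
Conditions: NiCl2(dppp) (2 mol%), THF/Et2O, 0 °C → reflux
Reagents that add atoms: none
Why: Kumada cross-coupling of an aryl bromide with a primary alkyl Grignard reagent; the bidentate phosphine on nickel favours reductive elimination over β-hydride elimination, and the methoxy groups are inert.

Step 9
Reactants: 15 1,2,3-trimethoxy-5-pentylbenzene
Product: 16 1-(2,3,4-trimethoxy-6-pentylphenyl)ethan-1-one
Conditions: AcCl, AlCl3, CH2Cl2, −10 → 0 °C
Reagents that add atoms: acetyl chloride, CC(Cl)=O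
Why: Friedel–Crafts acylation; the two open positions of 15 are equivalent (each ortho to pentyl and to an outer methoxy, para to the other outer methoxy), so only one ketone can form. Any loss of a methyl group caused by AlCl3 is of no consequence because step 10 removes all three.

Step 10
Reactants: 16 1-(2,3,4-trimethoxy-6-pentylphenyl)ethan-1-one
Product: 17 1-(2,3,4-trihydroxy-6-pentylphenyl)ethan-1-one
Conditions: BBr3 (4 equiv), CH2Cl2, −78 °C → rt; then H2O, under argon
Reagents that add atoms: none
Why: Lewis acid cleavage of aryl methyl ethers by BBr3 (bromide attacks the O-methyl of the boron-complexed ether); ketone and alkyl chain are untouched, and 17 is kept under inert gas because the free vicinal triol is air-sensitive.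

Step 11
Reactants: 17 1-(2,3,4-trihydroxy-6-pentylphenyl)ethan-1-one
Product: 18 1-[4-(benzyloxy)-2,3-dihydroxy-6-pentylphenyl]ethan-1-one
Conditions: BnBr (1.05 equiv), Li2CO3, DMF, 45 °C
Reagents that add atoms: benzyl bromide, BrCc1ccccc1
Why: Williamson etherification with a weak base; O4–H, para to the acetyl group, is the most acidic hydroxyl, O2–H is chelated to the ketone and O3–H is an ordinary phenol, so one equivalent of benzyl bromide should alkylate O4.

Step 12
Reactants: 18 1-[4-(benzyloxy)-2,3-dihydroxy-6-pentylphenyl]ethan-1-one
Product: 19 1-[4-(benzyloxy)-2-hydroxy-3-(methoxymethoxy)-6-pentylphenyl]ethan-1-one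
Conditions: MOMCl (1.2 equiv), i-Pr2NEt, CH2Cl2, 0 °C
Reagents that add atoms: chloromethyl methyl ether, COCCl
Why: Alkylation of the free phenol O3–H with a hindered amine base; O2–H stays locked in its hydrogen bond to the acetyl carbonyl, so the acid-labile mask lands on the oxygen that is to be acylated later.

Step 13
Reactants: 19 1-[4-(benzyloxy)-2-hydroxy-3-(methoxymethoxy)-6-pentylphenyl]ethan-1-one
Product: 20 1-[2,4-bis(benzyloxy)-3-(methoxymethoxy)-6-pentylphenyl]ethan-1-one
Conditions: BnBr, K2CO3, DMF, 60 °C
Reagents that add atoms: benzyl bromide, BrCc1ccccc1
Why: Williamson etherification of the chelated phenol, now the only free hydroxyl, under forcing conditions; carbonate does not enolise the methyl ketone.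

Step 14
Reactants: 20 1-[2,4-bis(benzyloxy)-3-(methoxymethoxy)-6-pentylphenyl]ethan-1-one
Product: 21 1-[2,4-bis(benzyloxy)-3-hydroxy-6-pentylphenyl]ethan-1-one
Conditions: 3 M aq. HCl, THF, 45 °C
Reagents that add atoms: none
Why: Acid hydrolysis of the methoxymethyl acetal; aryl benzyl ethers and the ketone withstand dilute aqueous acid at this temperature, so only O3 is set free.

Step 15
Reactants: 12 4-(benzyloxy)-2-methoxy-6-propylbenzoic acid; 21 1-[2,4-bis(benzyloxy)-3-hydroxy-6-pentylphenyl]ethan-1-one
Product: 23 3-acetyl-2,6-bis(benzyloxy)-4-pentylphenyl 4-(benzyloxy)-2-methoxy-6-propylbenzoate, via acid chloride 22 (not isolated)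
Conditions: (COCl)2, DMF (cat.), CH2Cl2, 0 °C → rt; evaporate; then 21, Et3N, DMAP (0.2 equiv), CH2Cl2, rt → reflux
Reagents that add atoms: none
Why: Acyl chloride formation catalysed by DMF, then DMAP-catalysed acylation of a phenol; 21 has a single free hydroxyl, so the ester can only form on O3, and the acid chloride is chosen to overcome the hindrance on both partners.

Step 16
Reactants: 23 3-acetyl-2,6-bis(benzyloxy)-4-pentylphenyl 4-(benzyloxy)-2-methoxy-6-propylbenzoate
Product: 24 3-acetyl-2,6-dihydroxy-4-pentylphenyl 4-hydroxy-2-methoxy-6-propylbenzoate
Conditions: H2 (1 atm), Pd/C (10%), EtOAc, rt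
Reagents that add atoms: none
Why: Hydrogenolysis of three aryl benzyl ethers under neutral conditions, which avoids the acyl migration that base would cause; the reaction is stopped at the calculated uptake so that the hindered aryl ketone and the ester are not reduced.

## Compound list

1 | methyl 3-oxohexanoate | CCCC(=O)CC(=O)OC | starting material
2 | ethylene glycol | OCCO | starting material
3 | methyl 2-(2-propyl-1,3-dioxolan-2-yl)acetate | CCCC1(CC(=O)OC)OCCO1 | intermediate
4 | methyl acetoacetate | CC(=O)CC(=O)OC | starting material
5 | dilithium dianion of methyl acetoacetate (not isolated) | [Li+].[Li+].[CH2-]C(=O)[CH-]C(=O)OC | intermediate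
6 | methyl 3,5-dioxo-6-(2-propyl-1,3-dioxolan-2-yl)hexanoate | CCCC1(CC(=O)CC(=O)CC(=O)OC)OCCO1 | intermediate
7 | methyl 3,5,7-trioxodecanoate | CCCC(=O)CC(=O)CC(=O)CC(=O)OC | intermediate
8 | methyl 2-hydroxy-4,6-dioxo-2-propylcyclohexane-1-carboxylate (cyclic aldol adduct, mixture of stereoisomers, not isolated) | CCCC1(O)CC(=O)CC(=O)C1C(=O)OC | intermediate
9 | methyl 2,4-dihydroxy-6-propylbenzoate | CCCc1cc(O)cc(O)c1C(=O)OC | intermediate
10 | methyl 4-(benzyloxy)-2-hydroxy-6-propylbenzoate | CCCc1cc(OCc2ccccc2)cc(O)c1C(=O)OC | intermediate
11 | methyl 4-(benzyloxy)-2-methoxy-6-propylbenzoate | CCCc1cc(OCc2ccccc2)cc(OC)c1C(=O)OC | intermediate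
12 | 4-(benzyloxy)-2-methoxy-6-propylbenzoic acid | CCCc1cc(OCc2ccccc2)cc(OC)c1C(O)=O | intermediate
13 | 5-bromo-1,2,3-trimethoxybenzene | COc1cc(Br)cc(OC)c1OC | starting material
14 | pentylmagnesium bromide | CCCCC[Mg]Br | starting material
15 | 1,2,3-trimethoxy-5-pentylbenzene | CCCCCc1cc(OC)c(OC)c(OC)c1 | intermediate
16 | 1-(2,3,4-trimethoxy-6-pentylphenyl)ethan-1-one | CCCCCc1cc(OC)c(OC)c(OC)c1C(C)=O | intermediate
17 | 1-(2,3,4-trihydroxy-6-pentylphenyl)ethan-1-one | CCCCCc1cc(O)c(O)c(O)c1C(C)=O | intermediate
18 | 1-[4-(benzyloxy)-2,3-dihydroxy-6-pentylphenyl]ethan-1-one | CCCCCc1cc(OCc2ccccc2)c(O)c(O)c1C(C)=O | intermediate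
19 | 1-[4-(benzyloxy)-2-hydroxy-3-(methoxymethoxy)-6-pentylphenyl]ethan-1-one | CCCCCc1cc(OCc2ccccc2)c(OCOC)c(O)c1C(C)=O | intermediate
20 | 1-[2,4-bis(benzyloxy)-3-(methoxymethoxy)-6-pentylphenyl]ethan-1-one | CCCCCc1cc(OCc2ccccc2)c(OCOC)c(OCc2ccccc2)c1C(C)=O | intermediate
21 | 1-[2,4-bis(benzyloxy)-3-hydroxy-6-pentylphenyl]ethan-1-one | CCCCCc1cc(OCc2ccccc2)c(O)c(OCc2ccccc2)c1C(C)=O | intermediate
22 | 4-(benzyloxy)-2-methoxy-6-propylbenzoyl chloride (not isolated) | CCCc1cc(OCc2ccccc2)cc(OC)c1C(Cl)=O | intermediate
23 | 3-acetyl-2,6-bis(benzyloxy)-4-pentylphenyl 4-(benzyloxy)-2-methoxy-6-propylbenzoate | CCCCCc1cc(OCc2ccccc2)c(OC(=O)c2c(CCC)cc(OCc3ccccc3)cc2OC)c(OCc2ccccc2)c1C(C)=O | intermediate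
24 | 3-acetyl-2,6-dihydroxy-4-pentylphenyl 4-hydroxy-2-methoxy-6-propylbenzoate | CCCCCc1cc(O)c(OC(=O)c2c(CCC)cc(O)cc2OC)c(O)c1C(C)=O | target

## Step count and least certain steps

Total step count: 16. Longest linear sequence: 9 steps (steps 1–7, then 15 and 16; the ring A branch, steps 8–14, then 15 and 16, is equally long).

**Step 4 (key step).** Ring closure may take the Claisen course (C6 on the ester carbon) or go through an enol oxygen instead of the aldol. Saponification followed by decarboxylation may intervene if the base is too strong or too warm, and cyclodehydration of the labile 7 may already begin under the acid of step 3. Fallback: the ring of 9 is built stepwise and then oxidised, instead of being formed by an aromatising aldol. Setting out from 4, conjugate addition to methyl (E)-hex-2-enoate followed by Claisen ring closure (NaOMe, MeOH, reflux) should give methyl 2,4-dioxo-6-propylcyclohexane-1-carboxylate F1. Bromination and dehydrobromination (Br2, DMF, 0 °C) should aromatise F1 to 9, where the route is rejoined.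

**Step 2.** Proton transfer from the ester methylene of 3 to the strongly basic 5 may compete with acylation and open the ketal ring by β-elimination; the acidic product also consumes base, so conversion may stall. Fallback: the chain is assembled from the other end without a ketal. Setting out from 4, its dianion 5 is acylated with N-methoxy-N-methylacetamide to give methyl 3,5-dioxohexanoate F2. F2 is deprotonated three times with LiN(i-Pr)2 and acylated at its terminal carbon with N-methoxy-N-methylbutanamide, which should give 7 directly; the route is rejoined at 7 and compounds 3 and 6 are bypassed.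

**Step 11.** Site selectivity between O4 and O3 may be lost, or alkylation may run on to a second benzyl group, because the acidity gap between the two hydroxyls is only moderate. Fallback: O3 and O4 are tied together first. Setting out from 17, heating with dichlorodiphenylmethane should give the ketal 1-(4-hydroxy-6-pentyl-2,2-diphenyl-1,3-benzodioxol-5-yl)ethan-1-one F3. Benzylation of the chelated hydroxyl (BnBr, K2CO3, DMF) gives 1-[4-(benzyloxy)-6-pentyl-2,2-diphenyl-1,3-benzodioxol-5-yl]ethan-1-one F4. Aqueous acetic acid at reflux releases 1-[2-(benzyloxy)-3,4-dihydroxy-6-pentylphenyl]ethan-1-one F5. Monobenzylation of the less hindered O4, para to the acetyl group (BnBr, Li2CO3, DMF), gives 21, where the route is rejoined; compounds 18–20 are bypassed.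

**Step 15.** Acyl transfer may be too slow because both partners are flanked on both sides, so that decomposition of the activated acid or acylation at the open ring A carbon competes. Fallback: the activation mode is changed from addition–elimination at an acyl chloride to an acylium pathway, which suits 2,6-disubstituted electron-rich benzoic acids. Setting out from 12 and 21 in toluene with trifluoroacetic anhydride, 12 forms 4-(benzyloxy)-2-methoxy-6-propylbenzoic trifluoroacetic anhydride F6, which ionises and is trapped by the hydroxyl of 21 to give 23, where the route is rejoined.

**Step 16.** Over-reduction of the aryl ketone, or incomplete cleavage of the two hindered benzyl ethers next to the ester, may occur; acyl migration to a neighbouring hydroxyl would follow if the medium turned basic. Fallback: Lewis acid debenzylation instead of hydrogenolysis. Setting out from 23, BCl3 with pentamethylbenzene as benzyl cation scavenger in CH2Cl2 at −78 °C should give 24 directly. The temperature is held low so that the methoxy group ortho to the ester carbonyl is not cleaved; no new compound is made.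

## Further compounds

F1 | step 4 | methyl 2,4-dioxo-6-propylcyclohexane-1-carboxylate (racemic, largely enolised, relative configuration immaterial) | CCCC1CC(=O)CC(=O)C1C(=O)OC
F2 | step 2 | methyl 3,5-dioxohexanoate | CC(=O)CC(=O)CC(=O)OC
F3 | step 11 | 1-(4-hydroxy-6-pentyl-2,2-diphenyl-1,3-benzodioxol-5-yl)ethan-1-one | CCCCCc1cc2OC(c3ccccc3)(c3ccccc3)Oc2c(O)c1C(C)=O
F4 | step 11 | 1-[4-(benzyloxy)-6-pentyl-2,2-diphenyl-1,3-benzodioxol-5-yl]ethan-1-one | CCCCCc1cc2OC(c3ccccc3)(c3ccccc3)Oc2c(OCc2ccccc2)c1C(C)=O
F5 | step 11 | 1-[2-(benzyloxy)-3,4-dihydroxy-6-pentylphenyl]ethan-1-one | CCCCCc1cc(O)c(O)c(OCc2ccccc2)c1C(C)=O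
F6 | step 15 | 4-(benzyloxy)-2-methoxy-6-propylbenzoic trifluoroacetic anhydride | CCCc1cc(OCc2ccccc2)cc(OC)c1C(=O)OC(=O)C(F)(F)F
F0 | step 16 | none | none
A1 | alternative 1 | 2-methoxy-6-propyl-4-(triisopropylsilyloxy)benzoic acid | CCCc1cc(O[Si](C(C)C)(C(C)C)C(C)C)cc(OC)c1C(O)=O
A2 | alternative 1 | (3-fluoro-5-methoxyphenoxy)tri(propan-2-yl)silane | COc1cc(F)cc(O[Si](C(C)C)(C(C)C)C(C)C)c1
A3 | alternative 2 | trans-4-acetyl-5-pentylcyclohexane-1,3-dione (racemic, one enantiomer drawn) | CCCCC[C@H]1CC(=O)CC(=O)[C@@H]1C(C)=O
A4 | alternative 2 | pentane-2,4-dione | CC(=O)CC(C)=O
A5 | alternative 2 | ethyl (E)-oct-2-enoate | CCCCC/C=C/C(=O)OCC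
A6 | alternative 2 | 1-(2,4-dihydroxy-6-pentylphenyl)ethan-1-one | CCCCCc1cc(O)cc(O)c1C(C)=O
A7 | alternative 3 | methyl 4-hydroxy-2-methoxy-6-propylbenzoate | CCCc1cc(O)cc(OC)c1C(=O)OC
A8 | alternative 3 | 1,1-dimethoxy-3-(trimethylsilyloxy)buta-1,3-diene | COC(OC)=CC(=C)O[Si](C)(C)C
A9 | alternative 3 | methyl hex-2-ynoate | CCCC#CC(=O)OC
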